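We keep the books in amounts, every entry a fraction of the starting material charged, and the account is the reagent, which starts in the second phase.

| setting | cedar | amber | red | teal | blue | green |
|---|---|---|---|---|---|---|
| starting material | 0.025 M | 0.025 M | 0.025 M | 0.025 M | 0.025 M | 0.025 M |
| reagent in the second phase | 1 equiv | 1.00 equiv | 2.00 equiv | 4.00 equiv | 8.00 equiv | 15.0 equiv |
| protic impurity | 0.019 M | 0.0125 M | 0.0125 M | 0.0125 M | 0.0125 M | 0.0125 M |
| remark | run made earlier |  |  |  |  |  |
| time |  | 1.0 h | 1.0 h | 1.0 h | 1.0 h | 1.0 h |
| volume of the second phase over the first |  | 0.25 | 0.25 | 0.25 | 0.25 | 0.25 |

- cedar (time / min: target / %): 2.00: 0.2; 6.00: 0.5; 10.0: 2.1; 15.0: 3.0; 20.0: 3.1; 30.0: 5.2; 40.0: 4.5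

(readings scatter by 0.5 percentage points)

- in the second phase: reagent in the second phase; everything else is in the first
- charges count per volume of the first phase; a concentration in a rate is the amount of a species over the volume of its own phase; every rate counts per litre of the first phase
- the earlier runs hold the two phases in the same ratio of volumes as the flask asked about
- "hardly changes" means that all values lie within two and a half points (for a concentration: within two and a half percent of the largest)
- no earlier run changes the charge of protic impurity; that part of a forecast is a guess

- amount of target at the end, in percent of the starting material charged for amber, red, teal, blue, green, in this order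
- how the row runs (falls all the way / hardly changes / rises all the way / rises, then falls / falls, then rises)

Cedar opens with 1 equiv. We book the protic impurity first, as our own assumption, at 0.760 of the charge, which leaves 0.240 as spare reagent. The last two target readings, 5.2% and 4.5%, agree within their scatter and average 0.0485 of the charge. That is the target entry so far, so 0.192 of the spare stands unbooked, more than target received. Readings that agree within their scatter can't show whether target has levelled off, so our guess that spare reagent also attacks target remains a guess.

In the new flasks the impurity entry is 0.500. Amber therefore has 0.500 spare, and scaling the cedar entry gives about 10.1% target. Our rule is the crossing charge, the reagent charge at which the spare equals the whole starting material: 1.50 equiv. Below it reagent is the limiting reagent, and each added portion can make target. Above it starting material is limiting, and the surplus can go on to target. Amber lies below the crossing and red above it, so we commit to a row that rises, then falls, turning at the crossing or beyond it. Cedar gives no pace from which to say how far beyond.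

The forecast differs from us, with 7.5%, 17%, 35%, 59% and 82%, a row that rises all the way, and says “Target rises throughout.”

    starting material ⇌ dormant form (K = 0.910, k = 0.460 h⁻¹)
    reagent in the reaction phase + protic impurity → quenched reagent (k = 120 L mol⁻¹ h⁻¹)
    starting material + reagent in the reaction phase → target (k = 8.90 L mol⁻¹ h⁻¹)
    reagent in the reaction phase ⇌ reagent in the second phase, rate k4*([reagent in the reaction phase] - [reagent in the second phase]/K4) per volume of the first phase (partition coefficient = 0.780, kL = 3.00 h⁻¹)
    reagent in the reaction phase + target → over-reacted product (k = 35.0 L mol⁻¹ h⁻¹)
    reagent in the reaction phase + target → over-reaction product (k = 1.80 L mol⁻¹ h⁻¹)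

The flasks give 7.19%, 11.1%, 12.0%, 7.29% and 2.45%, so the row rises, then falls, turning at 3.2 equiv. Blue after 1.00 h holds 50.3% over-reacted product, more than its 7.29% target. The turn stands at twice the crossing of 1.50 equiv, so the row keeps climbing for a while past it. Green is charged at ten times the crossing, and after 1.00 h it holds 2.45% target beside 74.1% over-reacted product.

The numbers in the tables stem from a simulated flask from invented constants, noise included.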